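**Plan**

1. Retrosynthesis: the 4'-O–Si and 7-O–prenyl bonds are cut first. Ring C is then opened at both O1–C2 and C4–C4a, which leads back to a phloroglucinol monoester of a trans-3-arylglycidic acid. The ester C–O bond and the oxirane are cut last, giving phloroglucinol and methyl ferulate.
2. Forward: rings A and B are bought. The ferulate chain on ring B is epoxidised and hung on one oxygen of ring A as an ester tether. Ring C then forms in one photochemical operation (acyl shift from O to C, then oxirane opening). O7-prenylation and desilylation finish the route.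
3. Enabling feature: ring A is a 1,3,5-trioxygenated benzene in which every ring carbon lies between two oxygens, so the migrating acyl group gives the same ketone wherever it lands and either neighbouring OH closes the same pyranone. C2 is benzylic to the para-oxygenated ring B, so a strained oxirane is opened there by that OH.
4. Stereochemistry: C3 comes from a catalytic asymmetric (chiral dioxirane) epoxidation of the E-cinnamate. C2 comes from anti opening of the trans-(2R,3S)-oxirane (inversion at the benzylic carbon), which gives the 2,3-trans (2R,3R) chromanone.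

Key step: step 5

Remark: methyl ferulate, phloroglucinol, prenyl bromide and 2,4,6-trichlorobenzoyl chloride are taken as purchased. The chiral ketone of step 2 is taken as an available catalyst, made in the L-series in the same way as its D-fructose-derived enantiomer, and is not counted as a step.

**Step 1**
Reactants: 1 methyl ferulate
Product: 2 methyl (E)-3-[3-methoxy-4-(triisopropylsilyloxy)phenyl]prop-2-enoate
Conditions: iPr3SiCl (1.2 equiv), imidazole (2.5 equiv), DMF, 20 °C
Reagents that add atoms: triisopropylsilyl chloride, CC(C)[Si](Cl)(C(C)C)C(C)C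
Why: Imidazole-promoted silyl ether formation masks the 4-hydroxyl, which would otherwise let the later aryl oxirane collapse to a quinone methide, and the bulky triisopropylsilyl group is chosen to survive aqueous bicarbonate, silanolate and carbonate in the following steps.

**Step 2**
Reactants: 2 silylated methyl ferulate
Product: 3 methyl (2R,3S)-3-[3-methoxy-4-(triisopropylsilyloxy)phenyl]oxirane-2-carboxylate
Conditions: L-fructose-derived 4,5-di-O-acetyl-1,2-O-isopropylidene ketone (25 mol%), KHSO5 (as 2KHSO5·KHSO4·K2SO4), NaHCO3, Bu4NHSO4 (cat.), MeCN/H2O, 0 °C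
Reagents that add atoms: potassium peroxymonosulfate, [K+].[O-]S(=O)(=O)OO
Why: Shi-type chiral dioxirane epoxidation of an E-cinnamate ester, in which the L-configured ketone, being the mirror image of the D-fructose-derived catalyst that turns E-cinnamates into (2S,3R)-glycidates, should deliver oxygen to the alkene face that gives the trans-(2R,3S)-epoxide and so fixes the later C3 stereocentre.

**Step 3**
Reactants: 3 methyl glycidate
Product: 4 potassium (2R,3S)-3-[3-methoxy-4-(triisopropylsilyloxy)phenyl]oxirane-2-carboxylate
Conditions: KOSiMe3 (1.05 equiv), THF, 0 → 20 °C; salt collected and used as such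
Reagents that add atoms: potassium trimethylsilanolate, C[Si](C)(C)[O-].[K+]
Why: Anhydrous ester cleavage with silanolate gives the glycidate directly as its stable potassium salt and avoids the free glycidic acid, which would decarboxylate, while both stereocentres and the hindered aryl silyl ether stay untouched.

**Step 4**
Reactants: 4 potassium glycidate; 5 2,4,6-trichlorobenzoyl chloride; 6 phloroglucinol
Product: 8 3,5-dihydroxyphenyl (2R,3S)-3-[3-methoxy-4-(triisopropylsilyloxy)phenyl]oxirane-2-carboxylate, via glycidic trichlorobenzoic mixed anhydride 7 (not isolated)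
Conditions: 5 (1.0 equiv), THF, 0 °C; then 6 (5 equiv), Et3N (1.5 equiv), DMAP (10 mol%), THF, 0 → 20 °C; excess 6 washed out with water
Reagents that add atoms: none
Why: Yamaguchi-type esterification in which the carboxylate is turned into the mixed anhydride 7 and DMAP passes the unhindered glycidoyl group to a phenol oxygen, the excess of the threefold-symmetric triol holding the reaction at the monoester and the cold basic medium leaving the oxirane closed.

**Step 5**
Reactants: 8 3,5-dihydroxyphenyl glycidate
Product: 10 (2R,3R)-3,5,7-trihydroxy-2-[3-methoxy-4-(triisopropylsilyloxy)phenyl]-2,3-dihydro-4H-chromen-4-one, via trihydroxyphenyl oxiranyl ketone 9 (not isolated)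
Conditions: hν (254 nm, low-pressure Hg lamp, quartz), degassed MeCN (0.005 M), 20 °C; then PPTS (5 mol%), same flask, dark, 20–40 °C
Reagents that add atoms: none
Why: Excitation of the aryl ester chromophore homolyses the ArO–C(=O) bond to a solvent-caged 3,5-dihydroxyphenoxyl/glycidoyl radical pair, which recombines at a ring carbon and rearomatises to the 2-hydroxyaryl oxiranyl ketone 9 (C4–C4a formed), whose freed ortho-hydroxyl, hydrogen-bonded to the new ketone, then opens the strained oxirane at the benzylic carbon (O1–C2 formed). The closest known reaction types are the photo-Fries rearrangement of aryl cinnamates to 2'-hydroxychalcones and the cyclisation of 2'-hydroxychalcone epoxides to trans-dihydroflavonols. Ring C closes in the 6-endo-tet mode, driven by release of the oxirane strain and preferred over 5-exo attack at the carbonyl-bearing carbon because the para-silyloxy group of ring B activates the benzylic C–O bond. The new stereocentre C2 is controlled by the epoxide carbon that becomes C3: anti opening inverts the benzylic carbon of the trans-(2R,3S)-oxirane and gives the 2,3-trans (2R,3R) product, and even a cation-like opening is steered by C3 to the diequatorial trans isomer. The step needs regioselective acyl migration and acylation at carbon ahead of any attack at the benzylic carbon: the threefold symmetry of ring A makes both ortho carbons and the para carbon deliver the same ketone and either flanking hydroxyl the same chromanone, and the neutral photochemical conditions keep the oxirane closed until the acyl group sits on carbon, so the competing Friedel–Crafts alkylation to a 4-aryl-dihydrocoumarin has no opening.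

**Step 6**
Reactants: 10 silylated trihydroxy-chromanone; 11 prenyl bromide (1-bromo-3-methylbut-2-ene)
Product: 12 (2R,3R)-3,5-dihydroxy-2-[3-methoxy-4-(triisopropylsilyloxy)phenyl]-7-[(3-methylbut-2-en-1-yl)oxy]-2,3-dihydro-4H-chromen-4-one
Conditions: 11 (1.1 equiv), K2CO3 (1.1 equiv), acetone, 20 °C, N2, dark
Reagents that add atoms: none
Why: Williamson ether synthesis under weak base, in which the 7-hydroxyl para to the carbonyl is the most acidic (a vinylogous acid) while the 5-hydroxyl is locked in a hydrogen bond to the ketone, the 3-hydroxyl is an alcohol and the 4'-oxygen is silylated, so one equivalent of carbonate and bromide should alkylate O7 only.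

**Step 7**
Reactants: 12 silylated prenyl ether
Product: 13 (2R,3R)-3,5-dihydroxy-2-(4-hydroxy-3-methoxyphenyl)-7-[(3-methylbut-2-en-1-yl)oxy]-2,3-dihydro-4H-chromen-4-one (target)
Conditions: Bu4NF (1.1 equiv), AcOH (1.5 equiv), THF, 0 °C
Reagents that add atoms: none
Why: Fluoride-mediated cleavage of the aryl silyl ether, buffered with acetic acid so that no free phenoxide base can open ring C or epimerise C2 or C3, with the prenyl aryl ether inert to fluoride.

**Compound list**

1 | methyl ferulate, methyl (E)-3-(4-hydroxy-3-methoxyphenyl)prop-2-enoate | COC(=O)/C=C/c1ccc(O)c(OC)c1 | starting material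
2 | methyl (E)-3-[3-methoxy-4-(triisopropylsilyloxy)phenyl]prop-2-enoate | COC(=O)/C=C/c1ccc(O[Si](C(C)C)(C(C)C)C(C)C)c(OC)c1 | intermediate
3 | methyl (2R,3S)-3-[3-methoxy-4-(triisopropylsilyloxy)phenyl]oxirane-2-carboxylate | COc1cc([C@H]2[C@H](C(=O)OC)O2)ccc1O[Si](C(C)C)(C(C)C)C(C)C | intermediate
4 | potassium (2R,3S)-3-[3-methoxy-4-(triisopropylsilyloxy)phenyl]oxirane-2-carboxylate | COc1cc([C@H]2[C@H](C(=O)[O-])O2)ccc1O[Si](C(C)C)(C(C)C)C(C)C.[K+] | intermediate
5 | 2,4,6-trichlorobenzoyl chloride | O=C(Cl)c1c(Cl)cc(Cl)cc1Cl | starting material
6 | phloroglucinol, benzene-1,3,5-triol | Oc1cc(O)cc(O)c1 | starting material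
7 | (2R,3S)-3-[3-methoxy-4-(triisopropylsilyloxy)phenyl]oxirane-2-carboxylic 2,4,6-trichlorobenzoic anhydride | COc1cc([C@H]2[C@H](C(=O)OC(=O)c3c(Cl)cc(Cl)cc3Cl)O2)ccc1O[Si](C(C)C)(C(C)C)C(C)C | intermediate
8 | 3,5-dihydroxyphenyl (2R,3S)-3-[3-methoxy-4-(triisopropylsilyloxy)phenyl]oxirane-2-carboxylate | COc1cc([C@H]2[C@H](C(=O)Oc3cc(O)cc(O)c3)O2)ccc1O[Si](C(C)C)(C(C)C)C(C)C | intermediate
9 | [(2R,3S)-3-[3-methoxy-4-(triisopropylsilyloxy)phenyl]oxiran-2-yl](2,4,6-trihydroxyphenyl)methanone | COc1cc([C@H]2[C@H](C(=O)c3c(O)cc(O)cc3O)O2)ccc1O[Si](C(C)C)(C(C)C)C(C)C | intermediate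
10 | (2R,3R)-3,5,7-trihydroxy-2-[3-methoxy-4-(triisopropylsilyloxy)phenyl]-2,3-dihydro-4H-chromen-4-one | COc1cc([C@H]2Oc3cc(O)cc(O)c3C(=O)[C@@H]2O)ccc1O[Si](C(C)C)(C(C)C)C(C)C | intermediate
11 | prenyl bromide, 1-bromo-3-methylbut-2-ene | CC(C)=CCBr | starting material
12 | (2R,3R)-3,5-dihydroxy-2-[3-methoxy-4-(triisopropylsilyloxy)phenyl]-7-[(3-methylbut-2-en-1-yl)oxy]-2,3-dihydro-4H-chromen-4-one | COc1cc([C@H]2Oc3cc(OCC=C(C)C)cc(O)c3C(=O)[C@@H]2O)ccc1O[Si](C(C)C)(C(C)C)C(C)C | intermediate
13 | (2R,3R)-3,5-dihydroxy-2-(4-hydroxy-3-methoxyphenyl)-7-[(3-methylbut-2-en-1-yl)oxy]-2,3-dihydro-4H-chromen-4-one | COc1cc([C@H]2Oc3cc(OCC=C(C)C)cc(O)c3C(=O)[C@@H]2O)ccc1O | target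

**Step count and risks**

Total step count: 7. Longest linear sequence: 7 steps (1 → 13).

Steps most likely to fail:

**Step 5.** Three processes could go wrong. Light absorbed by the silyloxy-methoxyphenyl oxirane chromophore could cleave the oxirane photochemically. The radical pair could escape the cage or lose CO. The reaction could also stall as the strongly absorbing chromanone builds up, and a late cyclisation could go 5-exo at the carbonyl-bearing carbon. The fallback uses known chemistry, sets out from 4 and 6, and comes back at 10. Salt 4 is coupled with N,O-dimethylhydroxylamine hydrochloride (1-ethyl-3-(3-dimethylaminopropyl)carbodiimide hydrochloride, N-methylmorpholine, CH2Cl2, 0 °C) to (2R,3S)-N-methoxy-N-methyl-3-[3-methoxy-4-(triisopropylsilyloxy)phenyl]oxirane-2-carboxamide F1. Phloroglucinol 6 is converted with chloromethyl methyl ether and iPr2NEt into 1,3,5-tris(methoxymethoxy)benzene F2. This is lithiated between two acetal oxygens (n-BuLi, THF, 0 °C) to 2,4,6-tris(methoxymethoxy)phenyllithium F3. Addition of F3 to F1 at −78 °C (Weinreb ketone synthesis) should give [(2R,3S)-3-[3-methoxy-4-(triisopropylsilyloxy)phenyl]oxiran-2-yl][2,4,6-tris(methoxymethoxy)phenyl]methanone F4. HCl in MeOH/THF at 40 °C then removes the three acetals, and the freed ortho-hydroxyl opens the oxirane at the benzylic carbon to 10.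

**Step 2.** Facial selectivity could be poor with this electron-rich cinnamate. The ketone catalyst could decay by Baeyer–Villiger oxidation faster than it epoxidises. The acid-sensitive aryl oxirane could be opened hydrolytically in the aqueous medium. The fallback sets out from 2 and comes back at 3. Alkene 2 is epoxidised without stereocontrol (dimethyldioxirane, acetone, 0 °C) to racemic methyl trans-3-[3-methoxy-4-(triisopropylsilyloxy)phenyl]oxirane-2-carboxylate F5. A kinetic resolution follows with a hydrolase of the lipase class (lipase from Serratia marcescens, toluene/aqueous phosphate buffer pH 8, 30 °C). It is expected to hydrolyse the (2S,3R)-ester and leave the (2R,3S)-ester 3. The acid from the unwanted enantiomer decarboxylates on work-up and is removed by a bisulfite wash.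

**Step 6.** Alkylation could occur at carbon (C6 or C8) or at O5 or O3 instead of O7. The phenoxide could open ring C with epimerisation at C2. Air could oxidise the product to the flavonol. The fallback sets out from 10 and comes back at 12. It is a Mitsunobu etherification with 3-methylbut-2-en-1-ol (PPh3, diisopropyl azodicarboxylate, THF, 0 °C). Under these neutral conditions only the most acidic hydroxyl (O7–H) is a competent pronucleophile, and the primary allylic alcohol is activated in preference to the hindered 3-hydroxyl. This fallback makes no new compound (F0).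

**Further compounds**

F1 | step 5 | (2R,3S)-N-methoxy-N-methyl-3-[3-methoxy-4-(triisopropylsilyloxy)phenyl]oxirane-2-carboxamide | COc1cc([C@H]2[C@H](C(=O)N(C)OC)O2)ccc1O[Si](C(C)C)(C(C)C)C(C)C
F2 | step 5 | 1,3,5-tris(methoxymethoxy)benzene | COCOc1cc(OCOC)cc(OCOC)c1
F3 | step 5 | 2,4,6-tris(methoxymethoxy)phenyllithium | [Li]c1c(OCOC)cc(OCOC)cc1OCOC
F4 | step 5 | [(2R,3S)-3-[3-methoxy-4-(triisopropylsilyloxy)phenyl]oxiran-2-yl][2,4,6-tris(methoxymethoxy)phenyl]methanone | COc1cc([C@H]2[C@H](C(=O)c3c(OCOC)cc(OCOC)cc3OCOC)O2)ccc1O[Si](C(C)C)(C(C)C)C(C)C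
F5 | step 2 | racemic methyl trans-3-[3-methoxy-4-(triisopropylsilyloxy)phenyl]oxirane-2-carboxylate, 1:1 (2R,3S) and (2S,3R) | COc1cc([C@H]2[C@H](C(=O)OC)O2)ccc1O[Si](C(C)C)(C(C)C)C(C)C.COc1cc([C@@H]2[C@@H](C(=O)OC)O2)ccc1O[Si](C(C)C)(C(C)C)C(C)C
F0 | step 6 | none | none
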